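All runs stem from a simulated flask from invented constants; noise was put on by code.

The left-handed product of this flask cannot pass half of what is charged, since in the proposed steps it comes from the left-handed substrate, which is that half of the racemate. A short meeting took this racemic share as the zero of its scale.

| flask | left-handed substrate | right-handed substrate | gas | free catalyst | remark | time |
|---|---|---|---|---|---|---|
| south | 2 M | 2 M | 200 mM (held) | 31 mM | run made earlier |  |
| north-east | 2 M | 2 M | 200 mM (held) | 69 mM | run made earlier |  |
| flask | 2.0 M | 2.0 M | 200 mM (held) | 46 mM |  | 6.0 d |

| run | time / d | left-handed substrate / % | left-handed product / % |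
|---|---|---|---|
| south | 0.625 | 25.5 | 24.9 |
| south | 1.25 | 19.3 | 30.9 |
| south | 3.00 | 19.0 | 32.0 |
| south | 8.00 | 19.1 | 31.7 |
| north-east | 1.67 | 5.4 | 44.5 |
| north-east | 4.00 | 5.1 | 44.0 |
| north-east | 5.00 | 5.7 | 44.1 |
| north-east | 8.00 | 5.7 | 44.6 |

(each reading ± 0.3 percentage points)

- free catalyst is single-handed; left-handed substrate and right-handed substrate are mirror images of each other, charged as a racemate, each of them at the stated concentration
- at the start none of partner is dissolved
- the numbers in the tables scatter with a standard deviation of 0.3 percentage points
- steps that have been proposed: free catalyst + left-handed substrate <-> catalyst intermediate A; free catalyst + right-handed substrate <-> catalyst intermediate B; partner + catalyst intermediate A -> free catalyst + left-handed product; partner + catalyst intermediate B -> free catalyst + right-handed product; partner + free catalyst -> spent catalyst; gas <-> partner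

* conversion of left-handed substrate and right-handed substrate together at 6.0 d
* amount of left-handed product at 6.0 d, in percent of the left-handed substrate and right-handed substrate together charged

The chair reported that the left-handed substrate stops well above zero, at 19.1% in the south run and 5.7% in the north-east run, and proposed that partner turns free catalyst into spent catalyst while it also makes product. The secretary then measured how far each run had gone from the racemic share. South gives 0.0310 /mM and north-east 0.0315 /mM, from different charges, and their mean 0.0313 /mM is the depth per catalyst, the logarithm of the racemic share over the stopped left-handed substrate, per [free catalyst] charged.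

For the asked flask, a kinetic resolution at 46 mM of free catalyst, the secretary reckoned 11.9% left-handed substrate, hence 38.1% left-handed product. The forecast, a colleague's, stood higher, at 38.3% left-handed product, and at a conversion of 46%, with the warning “The right-handed side was never measured, so conversion rests on assumed selectivity”.

The asked flask gave 38.4% left-handed product and a conversion of 51.9%, which is 5.9 percentage points above the forecast.

    free catalyst + left-handed substrate ⇌ catalyst intermediate A (K = 1.10 /M, k = 925 /M/h)
    free catalyst + right-handed substrate ⇌ catalyst intermediate B (K = 0.680 /M, k = 1280 /M/h)
    partner + catalyst intermediate A → free catalyst + left-handed product (k = 62.3 /M/h)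
    partner + catalyst intermediate B → free catalyst + right-handed product (k = 21.4 /M/h)
    partner + free catalyst → spent catalyst (k = 2.12 /M/h)
    gas ⇌ partner, rate k6*(csat - [partner]) (kL = 1.55 /h)

The neighbouring flask, charged with 0.11 M of free catalyst, takes the same reckoning: the depth per catalyst gives 1.60% left-handed substrate, and that flask held 1.59%, with 48.4% left-handed product. Right-handed substrate can be treated alike once the 36.5% of it in the asked flask at 6.00 d is known: its depth per catalyst is 0.00682 /mM, smaller than the left-handed one. In the neighbouring flask that depth gives 23.6% right-handed substrate, and the flask held 23.8%.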